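**Retrosynthetic overview**
1. Target ⇒ eudesmane-4β,6β,9β-triol. The O6–acyl C–O bond is made last, by oxidative opening of a cinnamylidene acetal that only the syn-diaxial 4β,6β-diol can form (new step).
2. Triol ⇒ 4β-hydroxyeudesmane-6,9-dione (hydride to the α face of both ketones) ⇒ eudesmane-6,9-dione by stereoretentive C4–H to C4–OH oxidation, the key C–O bond on the finished skeleton.
3. Dione ⇒ cis-fused enedione adduct (hydrogenation, then thermodynamic epimerisation at C5 and C7).
4. Adduct ⇒ thymoquinone + (E)-piperylene (catalytic enantioselective Diels–Alder reaction).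
5. Ring order: ring B is bought as the quinone ring, and ring A is closed onto it in the first step. No C–C bond is formed afterwards.

Convention: eudesmane numbering is used. Ring A is C1–C5 plus C10 and ring B is C5–C10. C4 carries methyl C15, C7 carries the isopropyl group, and C10 carries the angular methyl C14. β is the face of the angular methyl and α is the opposite face.

Assumption: the facial sense of the (R)-catalyst in step 1 is inferred from its known behaviour toward acrylates, which bind through the same two-point B–O / α-C–H···O mode. If a test run gave the mirror-image adduct, the equally available (S)-catalyst would be used and nothing else changes.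

**Step 1**
Reactants: 1 thymoquinone (2-isopropyl-5-methyl-1,4-benzoquinone); 2 (E)-penta-1,3-diene (trans-piperylene)
Product: 3 cis-fused adduct (4aS,8R,8aR)-4a,8-dimethyl-2-(propan-2-yl)-4a,5,8,8a-tetrahydronaphthalene-1,4-dione (eudesma-2,7-diene-6,9-dione with 4α-CH3, 5β-H, 10β-CH3)
Conditions: (R)-3,3-diphenyl-1-(2-methylphenyl)tetrahydro-1H,3H-pyrrolo[1,2-c][1,3,2]oxazaborole (20 mol %) + HN(SO2CF3)2 (18 mol %), 2 (4 equiv; the Z isomer in technical piperylene is inert), CH2Cl2, −78 to −40 °C, 36 h
Reagents that add atoms: none
Why: Catalytic enantioselective Diels–Alder reaction: the cationic oxazaborolidine binds the C6 carbonyl on the lone pair next to C5–H (B–O bond plus C5–H···O contact), so the less hindered methyl-substituted C5=C10 bond reacts, the nucleophilic CH2 end of the diene bonds to the β-carbon C10 and the CHCH3 end to C5, and endo addition to the unshielded α face sets C10 (methyl β), C5 (H β, cis fusion) and C4 (methyl α, H β) in one event.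

**Step 2**
Reactants: 3 cis-fused adduct
Product: 5 trans-fused (2S,4aS,8R,8aS)-4a,8-dimethyl-2-(propan-2-yl)octahydronaphthalene-1,4-dione (eudesmane-6,9-dione with 4α-CH3, 5α-H, 7β-isopropyl), via cis-fused saturated dione 4 (not isolated)
Conditions: H2 (1 atm), Pd/C (10 wt % Pd, 5 mol %), EtOAc, rt; filter, concentrate; NaOMe (0.3 equiv), MeOH, rt, 12 h
Reagents that add atoms: none
Why: Heterogeneous catalytic hydrogenation saturates both C=C bonds, and the following base-mediated epimerisation through the C6 enolates is under thermodynamic control, which drains 4 into the chair–chair trans-decalin with 5α-H and equatorial 7β-isopropyl (estimated about 1.5 kcal/mol below the best cis isomer, the same preference as in 5α-6-oxo steroids), while C4 and C10 cannot enolise.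

**Step 3**
Reactants: 5 trans-fused eudesmane-6,9-dione
Product: 6 (2S,4aS,8S,8aR)-8-hydroxy-4a,8-dimethyl-2-(propan-2-yl)octahydronaphthalene-1,4-dione (4β-hydroxyeudesmane-6,9-dione)
Conditions: methyl(trifluoromethyl)dioxirane (1.5 equiv, ca. 0.5 M in 1,1,1-trifluoroacetone), CH2Cl2, −20 to 0 °C, 2 h
Reagents that add atoms: methyl(trifluoromethyl)dioxirane, CC1(C(F)(F)F)OO1
Why: Dioxirane C–H hydroxylation (concerted oxygen insertion with retention): C5–H and C7–H are switched off as α-keto C–H bonds, the isopropyl methine is shielded by its two methyls and the neighbouring carbonyl, and the axial 4β-H, exposed because C6 is trigonal and accelerated by release of its syn-axial strain with the angular methyl, is replaced by OH on the same face, which sets the C4 carbinol centre (4β-OH, 4α-CH3).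

**Step 4**
Reactants: 6 4β-hydroxyeudesmane-6,9-dione
Product: 7 (1R,2S,4S,4aS,8S,8aS)-4a,8-dimethyl-2-(propan-2-yl)decahydronaphthalene-1,4,8-triol (eudesmane-4β,6β,9β-triol)
Conditions: NaBH4 (3 equiv), CeCl3·7H2O (2 equiv), MeOH, −40 °C to rt
Reagents that add atoms: none
Why: Luche-type borohydride reduction under substrate control: the β face of both carbonyls is blocked by the axial angular methyl (and for C6 also by the axial 4β-OH), so hydride enters from the α face, giving the axial 6β-OH (as with 6-oxo steroids) and, by axial attack, the equatorial 9β-OH, while the mildly acidic CeCl3 medium suppresses retro-aldol opening of the β-hydroxy ketone.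

**Step 5**
Reactants: 7 eudesmane-4β,6β,9β-triol; 8 (E)-cinnamaldehyde dimethyl acetal
Product: 11 6β-[(E)-cinnamoyloxy]eudesmane-4β,9β-diol (target CNP0184465.1), via cinnamylidene acetal 9 (not isolated), via dioxanylium ion 10 (not isolated)
Conditions: 8 (1.05 equiv), pyridinium 4-toluenesulfonate (5 mol %), toluene, 45 °C, 150 mbar (MeOH stripped); then CH2Cl2/pH 7 phosphate buffer 18:1, 2,3-dichloro-5,6-dicyano-1,4-benzoquinone (DDQ, 1.3 equiv), 0 °C to rt, 2 h
Reagents that add atoms: water, O
Why: Proposed new method: diol-gated oxidative acylation, in which only the syn-diaxial 4β,6β-diol can close a six-membered cinnamylidene acetal (9, styryl equatorial, chair tilted away from the angular methyl) whereas the isolated 9β-OH can form only a labile mixed acetal that reverts, so the acyl carbon is parked on O4/O6 at the aldehyde oxidation level; DDQ then abstracts the doubly oxygen-activated cinnamylic acetal hydride (the styrene π system is about as oxidisable as a p-methoxyphenyl ring) to give the 2-styryl-1,3-dioxan-2-ylium ion 10, water adds, and the hemi-orthoester expels the more basic and more crowded tertiary O4, leaving the (E)-cinnamate on the hindered axial O6 without any acyl transfer to that oxygen and without touching a stereocentre; the closest known reaction types are the DDQ/water opening of p-methoxybenzylidene acetals to hydroxy p-methoxybenzoates and the Hanessian–Hullar opening of benzylidene acetals, neither shown for cinnamylidene acetals nor used to override the normal equatorial-over-axial acylation order of a free triol.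

**Compound list**
1 | thymoquinone (2-isopropyl-5-methyl-1,4-benzoquinone) | CC1=CC(=O)C(C(C)C)=CC1=O | starting material
2 | (E)-penta-1,3-diene | C=C/C=C/C | starting material
3 | cis-fused adduct, eudesma-2,7-diene-6,9-dione (4α-CH3, 5β-H, 10β-CH3) | CC(C)C1=CC(=O)[C@@]2(C)CC=C[C@@H](C)[C@H]2C1=O | intermediate
4 | cis-fused saturated eudesmane-6,9-dione (5β-H, C7 epimer mixture, not isolated) | CC(C)C1CC(=O)[C@@]2(C)CCC[C@@H](C)[C@H]2C1=O | intermediate
5 | trans-fused eudesmane-6,9-dione (4α-CH3, 5α-H, 7β-isopropyl, 10β-CH3) | CC(C)[C@@H]1CC(=O)[C@@]2(C)CCC[C@@H](C)[C@@H]2C1=O | intermediate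
6 | 4β-hydroxyeudesmane-6,9-dione | CC(C)[C@@H]1CC(=O)[C@@]2(C)CCC[C@](C)(O)[C@@H]2C1=O | intermediate
7 | eudesmane-4β,6β,9β-triol | CC(C)[C@@H]1C[C@H](O)[C@@]2(C)CCC[C@](C)(O)[C@@H]2[C@@H]1O | intermediate
8 | (E)-cinnamaldehyde dimethyl acetal | COC(OC)/C=C/c1ccccc1 | starting material
9 | 4β,6β-O-[(E)-cinnamylidene] acetal of 7 (styryl equatorial, 9β-OH free, not isolated) | CC(C)[C@@H]1C[C@H](O)[C@@]2(C)CCC[C@](C)(O3)[C@@H]2[C@@H]1O[C@H]3/C=C/c1ccccc1 | intermediate
10 | 2-styryl-1,3-dioxan-2-ylium ion bridging O4 and O6 (not isolated) | CC(C)[C@@H]1C[C@H](O)[C@@]2(C)CCC[C@](C)(O3)[C@@H]2[C@@H]1[O+]=C3/C=C/c1ccccc1 | intermediate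
11 | (1R,2S,4S,4aS,8S,8aS)-4,8-dihydroxy-4a,8-dimethyl-2-(propan-2-yl)decahydronaphthalen-1-yl (E)-3-phenylprop-2-enoate | CC(C)[C@@H]1C[C@H](O)[C@@]2(C)CCC[C@](C)(O)[C@@H]2[C@@H]1OC(=O)/C=C/c1ccccc1 | target

**Totals**
Total step count: 5. Longest linear sequence: 5 (from 1).

**Three steps most likely to fail**

1. Step 5 (the proposed new step).
   - Risks: slow closure of the acetal onto the tertiary 4β-OH, acid-induced loss of that OH, sluggish hydride abstraction, or collapse to the O4 ester.
   - Fallback (known chemistry only, sets out from 6 and comes back at 11): reduction and acylation are reordered so that two secondary alcohols never compete. Compound 6 is treated with Et2BOMe and then NaBH4 (THF/MeOH, −78 °C, Narasaka–Prasad conditions). The boron chelate between the 4β-OH and the C6 carbonyl activates only this ketone, and hydride enters from the α face to give 4β,6β-dihydroxyeudesman-9-one F1. Its only secondary hydroxyl is esterified with (E)-cinnamoyl chloride (DMAP, Et3N, CH2Cl2, reflux) to 6β-cinnamoyloxy-4β-hydroxyeudesman-9-one F2. NaBH4/CeCl3·7H2O (MeOH, −20 °C) then reduces the C9 ketone by axial attack to 11, leaving the cinnamate untouched. This is one step longer.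

2. Step 3.
   - Risks: C4–H lies β to the C6 carbonyl and is electronically deactivated, so attack at the isopropyl methine or at the C2/C3 methylenes may compete.
   - Fallback (sets out from 5 and comes back at 7): the oxidation is moved to the ester oxidation level, where the oxygen functions deactivate C4–H far less. Compound 5 is reduced (NaBH4, CeCl3·7H2O, MeOH) to eudesmane-6β,9β-diol F3. This is acetylated (Ac2O, DMAP, pyridine, 60 °C) to 6β,9β-diacetoxyeudesmane F4. Hydroxylation with methyl(trifluoromethyl)dioxirane (CH2Cl2, 0 °C) gives 6β,9β-diacetoxyeudesman-4β-ol F5. LiAlH4 (THF, 0 °C to rt) then frees 7.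

3. Step 1.
   - Risks: low rate with the trisubstituted quinone double bond, imperfect choice between the two double bonds or of the diene orientation, or insufficient enantiomeric excess.
   - Fallback (sets out from 1 and 2 and comes back at 3): catalyst control of absolute configuration is given up in favour of resolution. The cycloaddition is promoted with BF3·OEt2 (CH2Cl2, −78 °C) and regioisomers are removed by chromatography. The racemate, which is 3 together with its mirror image ent-adduct F6, is separated by preparative chromatography on a cellulose tris(3,5-dimethylphenylcarbamate) phase. F6 is discarded.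

**Further compounds**
F1 | step 5 | 4β,6β-dihydroxyeudesman-9-one | CC(C)[C@@H]1CC(=O)[C@@]2(C)CCC[C@](C)(O)[C@@H]2[C@@H]1O
F2 | step 5 | 6β-[(E)-cinnamoyloxy]-4β-hydroxyeudesman-9-one | CC(C)[C@@H]1CC(=O)[C@@]2(C)CCC[C@](C)(O)[C@@H]2[C@@H]1OC(=O)/C=C/c1ccccc1
F3 | step 3 | eudesmane-6β,9β-diol (4α-CH3, 5α-H) | CC(C)[C@@H]1C[C@H](O)[C@@]2(C)CCC[C@@H](C)[C@@H]2[C@@H]1O
F4 | step 3 | 6β,9β-diacetoxyeudesmane | CC(C)[C@@H]1C[C@H](OC(C)=O)[C@@]2(C)CCC[C@@H](C)[C@@H]2[C@@H]1OC(C)=O
F5 | step 3 | 6β,9β-diacetoxyeudesman-4β-ol | CC(C)[C@@H]1C[C@H](OC(C)=O)[C@@]2(C)CCC[C@](C)(O)[C@@H]2[C@@H]1OC(C)=O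
F6 | step 1 | ent-adduct (mirror image of 3) | CC(C)C1=CC(=O)[C@]2(C)CC=C[C@H](C)[C@@H]2C1=O
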